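**Plan**

- Retrosynthesis: the acid and both phenols are unveiled last from three benzyl groups, the two acetates come from a diol, and the C2' oxygen comes from a C2'–B bond.
- Central cut: the bond from ring carbon C6 to benzylic C1' and the C2'–C3' bond are broken together. The triad ring C6–C1'H2–C2'H(O)–unbranched alkyl is what a vinyl group becomes when it takes an aryl group on its terminal carbon and an alkyl group plus boron on its internal carbon.
- Fragments: aryl triflate 9 (two steps from 2,4,6-trihydroxybenzoic acid, ring bought with its substitution pattern), alkyl pinacol boronate 6 for C3'–C13' (three steps from (R)-propylene oxide), and vinyllithium for C1'–C2'.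
- Forward order: 6 and 9 are made separately and joined with vinyllithium in one catalytic three-component step, followed by desilylation, B-to-O oxidation, double acetylation and hydrogenolysis. The C2' acetate is in place before the acid is freed, so the dihydroisocoumarin cannot form.
- Stereochemistry: C12' (R) comes from (R)-propylene oxide; C2' (S) is set by the chiral palladium catalyst in the joining step and kept by stereoretentive oxidation.

Key step: step 6

Assumption: the (Sp,Sp) enantiomer of MandyPhos is taken to deliver the (S)-boronate 11; if the sense of induction proves opposite on this substrate, the mirror-image ligand is used with no other change.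

**Route**

Step 1
Reactants: 1 8-bromooct-1-ene; 2 (R)-2-methyloxirane
Product: 4 (R)-undec-10-en-2-ol, via oct-7-en-1-ylmagnesium bromide 3 (not isolated)
Conditions: Mg, THF, rt; then CuI (10 mol%), 2, THF, −30 to 0 °C; 1 M HCl quench
Reagents that add atoms: none
Why: Copper-catalysed Grignard opening of a terminal epoxide (SN2 at the unsubstituted CH2) leaves the stereocentre of 2 untouched, so it becomes C12' of the target with the (R) configuration already in place.

Step 2
Reactants: 4 (R)-undec-10-en-2-ol
Product: 5 triethyl{[(2R)-undec-10-en-2-yl]oxy}silane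
Conditions: Et3SiCl, imidazole, CH2Cl2, 0 °C to rt
Reagents that add atoms: chlorotriethylsilane, CC[Si](Cl)(CC)CC
Why: Standard silylation of a secondary alcohol; the triethylsilyl ether withstands the organolithium and palladium steps ahead yet falls to mild acid that a pinacol boronate tolerates.

Step 3
Reactants: 5 triethyl{[(2R)-undec-10-en-2-yl]oxy}silane
Product: 6 triethyl{[(2R)-11-(4,4,5,5-tetramethyl-1,3,2-dioxaborolan-2-yl)undecan-2-yl]oxy}silane
Conditions: HBpin, [Ir(cod)Cl]2 (1.5 mol%), dppm (3 mol%), CH2Cl2, rt
Reagents that add atoms: pinacolborane, CC1(C)OBOC1(C)C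
Why: Iridium-catalysed hydroboration of a terminal alkene with pinacolborane is anti-Markovnikov and should give the primary alkyl pinacol boronate that serves as the migrating group; the silyl ether and the stereocentre are not involved.

Step 4
Reactants: 7 2,4,6-trihydroxybenzoic acid
Product: 8 benzyl 2,4-bis(benzyloxy)-6-hydroxybenzoate
Conditions: BnBr (3.05 equiv), K2CO3, DMF, 0 °C to rt
Reagents that add atoms: benzyl bromide, BrCc1ccccc1
Why: Williamson alkylation takes the carboxylate first, then the 4-hydroxyl and one 2-hydroxyl, while the last hydroxyl, held in a hydrogen bond to the new ester carbonyl, is the least nucleophilic and should stay free when benzyl bromide is limited to three equivalents.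

Step 5
Reactants: 8 benzyl 2,4-bis(benzyloxy)-6-hydroxybenzoate
Product: 9 benzyl 2,4-bis(benzyloxy)-6-{[(trifluoromethyl)sulfonyl]oxy}benzoate
Conditions: Tf2O, pyridine, CH2Cl2, 0 °C
Reagents that add atoms: trifluoromethanesulfonic anhydride, O=S(=O)(OS(=O)(=O)C(F)(F)F)C(F)(F)F
Why: O-Sulfonylation of the remaining chelated phenol gives an aryl triflate whose ortho ester activates it towards oxidative addition, as in the widely used 2,4-dialkoxy-6-triflyloxybenzoate coupling partners.

Step 6
Reactants: 6 triethyl{[(2R)-11-(4,4,5,5-tetramethyl-1,3,2-dioxaborolan-2-yl)undecan-2-yl]oxy}silane; 9 benzyl 2,4-bis(benzyloxy)-6-{[(trifluoromethyl)sulfonyl]oxy}benzoate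
Product: 11 benzyl 2,4-bis(benzyloxy)-6-[(2S,12R)-2-(4,4,5,5-tetramethyl-1,3,2-dioxaborolan-2-yl)-12-(triethylsilyloxy)tridecyl]benzoate, via lithium vinylborate complex 10 (not isolated)
Conditions: 6 (1.2 equiv), vinyllithium (1.1 equiv, halide-free, from Sn(CH=CH2)4 and n-BuLi), Et2O, 0 °C to rt, evaporate; then 9 (1.0 equiv), Pd(OAc)2 (2 mol%), (Sp,Sp)-MandyPhos (C52H50FeN2P2, 2.4 mol%), THF, 60 °C
Reagents that add atoms: vinyllithium, [Li]C=C
Why: Vinyllithium adds to the boron of 6 to give the four-coordinate vinylborate 10; zerovalent palladium carrying the chiral ferrocenyl bisphosphine inserts into the C–OTf bond of 9, and the resulting cationic arylpalladium species (divalent palladium) binds the vinyl group of 10 and triggers a 1,2-metallate shift in which the primary alkyl group moves from boron to the internal vinyl carbon anti to palladium while palladium bonds to the terminal carbon, after which reductive elimination forms the aryl–CH2 bond and returns zerovalent palladium. The closest known reaction type is the palladium-catalysed enantioselective conjunctive cross-coupling of vinylboron ate complexes with aryl triflates, which is established for alkyl migrating groups and electron-rich aryl triflates. No ring is closed. The new stereocentre C2' is set by the ligand, which decides the face of the coordinated vinyl group that palladium occupies during the shift, the distant C12' centre being a spectator, and the C–B bond formed stands in for the C2' oxygen. The step needs the conjunctive pathway to win over direct Suzuki-type transfer of the vinyl group and over β-hydride elimination from the alkylpalladium intermediate; the non-coordinating triflate of 9 (cationic palladium, strong alkene binding), the halide-free medium and the rigid bidentate ligand should secure this, and the ortho ester of 9 speeds oxidative addition. No free organolithium is left to attack the benzyl ester because 6 is used in slight excess over vinyllithium.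

Step 7
Reactants: 11 benzyl 2,4-bis(benzyloxy)-6-[(2S,12R)-2-(4,4,5,5-tetramethyl-1,3,2-dioxaborolan-2-yl)-12-(triethylsilyloxy)tridecyl]benzoate
Product: 12 benzyl 2,4-bis(benzyloxy)-6-[(2S,12R)-12-hydroxy-2-(4,4,5,5-tetramethyl-1,3,2-dioxaborolan-2-yl)tridecyl]benzoate
Conditions: PPTS (cat.), MeOH/CH2Cl2, rt
Reagents that add atoms: none
Why: Acid-catalysed methanolysis cleaves a secondary triethylsilyl ether under conditions that leave the pinacol boronate, the benzyl ethers and the hindered benzyl ester alone, and it is done before the oxidation so that no free C2' hydroxyl yet faces the ester.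

Step 8
Reactants: 12 benzyl 2,4-bis(benzyloxy)-6-[(2S,12R)-12-hydroxy-2-(4,4,5,5-tetramethyl-1,3,2-dioxaborolan-2-yl)tridecyl]benzoate
Product: 13 benzyl 2,4-bis(benzyloxy)-6-[(2S,12R)-2,12-dihydroxytridecyl]benzoate
Conditions: NaBO3·4H2O, THF/H2O (1:1), rt; extractive work-up, crude used at once
Reagents that add atoms: sodium perborate, [Na+].[Na+].O[B-]1(O)OO[B-](O)(O)OO1
Why: Perborate oxidation of a secondary alkyl pinacol boronate proceeds by a 1,2-shift of carbon from boron to oxygen with retention, so the (S) configuration at C2' is kept, and the nearly neutral medium is chosen to keep the new hydroxyl from closing onto the flanking ester.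

Step 9
Reactants: 13 benzyl 2,4-bis(benzyloxy)-6-[(2S,12R)-2,12-dihydroxytridecyl]benzoate
Product: 14 benzyl 2,4-bis(benzyloxy)-6-[(2S,12R)-2,12-diacetoxytridecyl]benzoate
Conditions: Ac2O, pyridine, DMAP (cat.), CH2Cl2, 0 °C to rt
Reagents that add atoms: acetic anhydride, CC(=O)OC(C)=O
Why: DMAP-catalysed acylation esterifies both secondary alcohols at once without touching either stereocentre and removes the C2' hydroxyl as a possible lactonising nucleophile before the acid is set free.

Step 10
Reactants: 14 benzyl 2,4-bis(benzyloxy)-6-[(2S,12R)-2,12-diacetoxytridecyl]benzoate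
Product: 15 2-[(2S,12R)-2,12-diacetoxytridecyl]-4,6-dihydroxybenzoic acid
Conditions: H2 (1 atm), Pd/C (10%), EtOAc, rt
Reagents that add atoms: none
Why: Catalytic hydrogenolysis cleaves the benzyl ester and both aryl benzyl ethers at their benzylic C–O bonds under neutral conditions in which the two secondary acetates and the homobenzylic C2'–O bond are inert, so the target should form without any hydrolytic step.

**Compound list**

1 | 8-bromooct-1-ene | C=CCCCCCCBr | starting material
2 | (R)-2-methyloxirane ((R)-propylene oxide) | C[C@@H]1CO1 | starting material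
3 | oct-7-en-1-ylmagnesium bromide | C=CCCCCCC[Mg]Br | intermediate
4 | (R)-undec-10-en-2-ol | C=CCCCCCCC[C@@H](C)O | intermediate
5 | triethyl{[(2R)-undec-10-en-2-yl]oxy}silane | C=CCCCCCCC[C@@H](C)O[Si](CC)(CC)CC | intermediate
6 | triethyl{[(2R)-11-(4,4,5,5-tetramethyl-1,3,2-dioxaborolan-2-yl)undecan-2-yl]oxy}silane | CC1(C)OB(CCCCCCCCC[C@@H](C)O[Si](CC)(CC)CC)OC1(C)C | intermediate
7 | 2,4,6-trihydroxybenzoic acid | OC(=O)c1c(O)cc(O)cc1O | starting material
8 | benzyl 2,4-bis(benzyloxy)-6-hydroxybenzoate | O=C(OCc1ccccc1)c1c(O)cc(OCc2ccccc2)cc1OCc1ccccc1 | intermediate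
9 | benzyl 2,4-bis(benzyloxy)-6-{[(trifluoromethyl)sulfonyl]oxy}benzoate | O=C(OCc1ccccc1)c1c(OS(=O)(=O)C(F)(F)F)cc(OCc2ccccc2)cc1OCc1ccccc1 | intermediate
10 | lithium [(10R)-10-(triethylsilyloxy)undecyl](vinyl)(pinacolato)borate | [Li+].C=C[B-]1(CCCCCCCCC[C@@H](C)O[Si](CC)(CC)CC)OC(C)(C)C(C)(C)O1 | intermediate
11 | benzyl 2,4-bis(benzyloxy)-6-[(2S,12R)-2-(4,4,5,5-tetramethyl-1,3,2-dioxaborolan-2-yl)-12-(triethylsilyloxy)tridecyl]benzoate | CC1(C)OB(OC1(C)C)[C@@H](CCCCCCCCC[C@@H](C)O[Si](CC)(CC)CC)Cc1cc(OCc2ccccc2)cc(OCc2ccccc2)c1C(=O)OCc1ccccc1 | intermediate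
12 | benzyl 2,4-bis(benzyloxy)-6-[(2S,12R)-12-hydroxy-2-(4,4,5,5-tetramethyl-1,3,2-dioxaborolan-2-yl)tridecyl]benzoate | CC1(C)OB(OC1(C)C)[C@@H](CCCCCCCCC[C@@H](C)O)Cc1cc(OCc2ccccc2)cc(OCc2ccccc2)c1C(=O)OCc1ccccc1 | intermediate
13 | benzyl 2,4-bis(benzyloxy)-6-[(2S,12R)-2,12-dihydroxytridecyl]benzoate | O[C@@H](CCCCCCCCC[C@@H](C)O)Cc1cc(OCc2ccccc2)cc(OCc2ccccc2)c1C(=O)OCc1ccccc1 | intermediate
14 | benzyl 2,4-bis(benzyloxy)-6-[(2S,12R)-2,12-diacetoxytridecyl]benzoate | CC(=O)O[C@@H](CCCCCCCCC[C@@H](C)OC(C)=O)Cc1cc(OCc2ccccc2)cc(OCc2ccccc2)c1C(=O)OCc1ccccc1 | intermediate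
15 | 2-[(2S,12R)-2,12-diacetoxytridecyl]-4,6-dihydroxybenzoic acid | CC(=O)O[C@@H](CCCCCCCCC[C@@H](C)OC(C)=O)Cc1cc(O)cc(O)c1C(=O)O | target

**Step count and risks**

Total step count: 10. Longest linear sequence: 8 (steps 1, 2, 3, 6, 7, 8, 9, 10).

Steps most likely to fail:

1. Step 6. Direct Suzuki-type transfer of the vinyl group to the aryl group may outrun the metallate shift, and the ortho ester next to the reacting carbon may slow the coupling or erode the facial selectivity at C2'. The fallback sets out from 6 and 9 and comes back at 11, forming the same aryl–CH2 bond in two stages. Zweifel vinylation of 6 (vinyllithium, then I2, then NaOMe, THF/MeOH, −78 °C to rt) should give the terminal alkene triethyl{[(2R)-tridec-12-en-2-yl]oxy}silane F1. Enantioselective diboration of F1 (B2pin2, Pt(dba)3, TADDOL-derived phosphonite ligand of the hand that gives the (R)-bis(boronate), THF, 60 °C) should give 2,2'-[(2R,12R)-12-(triethylsilyloxy)tridecane-1,2-diyl]bis(4,4,5,5-tetramethyl-1,3,2-dioxaborolane) F2. The primary C–B bond of F2, activated by the neighbouring boronate, is then coupled selectively with 9 (Pd(OAc)2, RuPhos, KOH, THF/H2O, 70 °C) to give 11; here C2' is set by the diboration catalyst.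

2. Step 8. The new C2' hydroxyl may close onto the neighbouring benzyl ester with loss of benzyl alcohol during oxidation or work-up. The fallback sets out from 13 (or its mixture with lactone) and comes back at 14. Lactonisation is driven to completion (DBU cat., toluene, 60 °C) to the dihydroisocoumarin (3S)-6,8-bis(benzyloxy)-3-[(10R)-10-hydroxyundecyl]isochroman-1-one F3, a stable compound that can be purified. F3 is opened with KOH (1.0 equiv, THF/H2O, then evaporation to dryness) to potassium 2,4-bis(benzyloxy)-6-[(2S,12R)-2,12-dihydroxytridecyl]benzoate F4, whose carboxylate cannot be attacked by the hydroxyl. Alkylation of F4 with BnBr in dry DMF at 0 °C regenerates 13 under neutral, water-free conditions, and Ac2O, DMAP and Et3N are added to the same flask to reach 14.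

3. Step 4. C-benzylation of the electron-rich ring, benzylation of the third hydroxyl, or decarboxylation before the carboxylate is alkylated may lower the selectivity. The fallback sets out from 7 and comes back at 8. Acetonide formation (acetone, CF3CO2H, (CF3CO)2O, 0 °C to rt) should give 5,7-dihydroxy-2,2-dimethyl-4H-1,3-benzodioxin-4-one F5, in which acid and one phenol are tied up. Exhaustive O-benzylation (BnBr, K2CO3, DMF, 60 °C) gives 5,7-bis(benzyloxy)-2,2-dimethyl-4H-1,3-benzodioxin-4-one F6. Ring opening with sodium benzyloxide (BnOH, NaH, THF, 0 °C) delivers the benzyl ester and frees exactly one ortho phenol, giving 8.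

**Further compounds**

F1 | step 6 | triethyl{[(2R)-tridec-12-en-2-yl]oxy}silane | C=CCCCCCCCCC[C@@H](C)O[Si](CC)(CC)CC
F2 | step 6 | 2,2'-[(2R,12R)-12-(triethylsilyloxy)tridecane-1,2-diyl]bis(4,4,5,5-tetramethyl-1,3,2-dioxaborolane) | CC1(C)OB(OC1(C)C)[C@@H](CCCCCCCCC[C@@H](C)O[Si](CC)(CC)CC)CB1OC(C)(C)C(C)(C)O1
F3 | step 8 | (3S)-6,8-bis(benzyloxy)-3-[(10R)-10-hydroxyundecyl]isochroman-1-one | O=C1O[C@@H](CCCCCCCCC[C@@H](C)O)Cc2cc(OCc3ccccc3)cc(OCc3ccccc3)c12
F4 | step 8 | potassium 2,4-bis(benzyloxy)-6-[(2S,12R)-2,12-dihydroxytridecyl]benzoate | [K+].O[C@@H](CCCCCCCCC[C@@H](C)O)Cc1cc(OCc2ccccc2)cc(OCc2ccccc2)c1C(=O)[O-]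
F5 | step 4 | 5,7-dihydroxy-2,2-dimethyl-4H-1,3-benzodioxin-4-one | CC1(C)OC(=O)c2c(O)cc(O)cc2O1
F6 | step 4 | 5,7-bis(benzyloxy)-2,2-dimethyl-4H-1,3-benzodioxin-4-one | CC1(C)OC(=O)c2c(OCc3ccccc3)cc(OCc3ccccc3)cc2O1
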